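**Retrosynthetic overview**
1. Last bond: acyl C–C(maleimide). An acyl radical from a decalin aldehyde adds to a 3-alkylmaleimide, and the imide ring is then re-dehydrogenated.
2. Key bond: C1–C8a of the decalin, closed 6-exo by an enamine-derived α-formyl radical onto the trisubstituted olefin of a cyclohexenyl carbinol, with H-atom transfer to C8 (sets C1, C8a, C8 and the cis ring fusion).
3. Cyclisation substrate: a (Z)-enal made by acetylide addition of a C6 alkynol (C2 from Rh-catalysed conjugate alkynylation of crotonaldehyde) to a 5-carbomethoxy-3-methylcyclohexenone (sets C4a), then semihydrogenation and oxidation. C6 is equilibrated after ring closure.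
4. Maleimide partner: Ir-catalysed branched allylic alkylation of a sulfonylsuccinimide, then sulfinate elimination.
5. Ring order: ring B first (desymmetrising aldol condensation of a 1,5-diketone), then ring A (radical cyclisation); the imide ring is carried in from maleimide.

Assumption: in steps 3, 4 and 13 the catalyst antipode named is the one expected by analogy to give the configuration drawn; if the sense proves reversed, the mirror-image catalyst is used and nothing else changes.

Decalin locants used in names and text: C1 (acyl-bearing), C2 (methyl), C3=C4, C4a (hydroxyl), C5, C6 (carboxyl), C7, C8 (methyl), C8a.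

**Route**

Step 1
Reactants: 1 methyl pent-4-enoate; 2 3-bromoprop-1-ene (allyl bromide)
Product: 3 methyl 2-(prop-2-en-1-yl)pent-4-enoate
Conditions: LiN(iPr)2 (1.1 equiv), THF, −78 °C; then 2, −78 °C to rt
Reagents that add atoms: none
Why: Ester enolate alkylation (SN2) of the lithium enolate with allyl bromide; the product carries two identical allyl arms, so no stereocentre arises.

Step 2
Reactants: 3 methyl 2-(prop-2-en-1-yl)pent-4-enoate
Product: 4 methyl 4-oxo-2-(2-oxopropyl)pentanoate
Conditions: PdCl2 (10 mol%), CuCl (20 mol%), O2 (1 atm), DMF/H2O 7:1, rt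
Reagents that add atoms: water, O
Why: Twofold Tsuji–Wacker oxidation converts both terminal alkenes into methyl ketones with Markovnikov selectivity, giving the symmetric 1,5-diketone without a stereocentre.

Step 3
Reactants: 4 methyl 4-oxo-2-(2-oxopropyl)pentanoate
Product: 6 methyl (1S)-3-methyl-5-oxocyclohex-3-ene-1-carboxylate, via ketol 5 (not isolated)
Conditions: 9-amino(9-deoxy)epiquinine (10 mol%), AcOH (30 mol%), toluene, −15 °C to rt
Reagents that add atoms: none
Why: Primary-amine-catalysed desymmetrising intramolecular aldol condensation (6-enolendo) in which the chiral enamine selects one of the two enantiotopic acetonyl arms as donor, which fixes the ester-bearing carbon as (S), and dehydration of ketol 5 gives the conjugated enone.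

Step 4
Reactants: 7 (E)-but-2-enal; 8 ethynyltri(propan-2-yl)silane
Product: 10 (3S)-3-methyl-5-[tri(propan-2-yl)silyl]pent-4-yn-1-ol, via alkynal 9 (not isolated)
Conditions: [Rh(OAc)(C2H4)2]2 (2.5 mol%), (R)-DTBM-SEGPHOS (6 mol%), MeOH, 40 °C; then NaBH4, 0 °C
Reagents that add atoms: none
Why: Rh-catalysed asymmetric conjugate alkynylation of an enal with a bulky silylacetylene (the bulk suppresses alkyne dimerisation), the ligand-controlled face of the β-carbon setting the methyl-bearing stereocentre (future C2), followed by in-flask borohydride reduction so that the volatile alkynal 9 is not handled.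

Step 5
Reactants: 10 (3S)-3-methyl-5-[tri(propan-2-yl)silyl]pent-4-yn-1-ol
Product: 11 (3S)-3-methylpent-4-yn-1-ol
Conditions: Bu4NF (1.1 equiv), THF (wet), 0 °C to rt
Reagents that add atoms: none
Why: Fluoride-mediated protodesilylation of the alkynylsilane; the stereocentre is not involved.

Step 6
Reactants: 11 (3S)-3-methylpent-4-yn-1-ol; 6 methyl (1S)-3-methyl-5-oxocyclohex-3-ene-1-carboxylate
Product: 12 methyl (1S,5S)-5-hydroxy-5-[(3S)-5-hydroxy-3-methylpent-1-yn-1-yl]-3-methylcyclohex-3-ene-1-carboxylate
Conditions: 11 (1.3 equiv), n-BuLi (2.6 equiv), THF, −78 to 0 °C; then 6, −78 °C; AcOH quench at −78 °C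
Reagents that add atoms: none
Why: 1,2-Addition of the lithium acetylide (alkoxide–acetylide dianion) to the enone carbonyl, faster than attack on the ester at −78 °C, with axial attack anti to the pseudo-equatorial ester (the usual course for 5-substituted cyclohex-2-enones) placing the alkynyl group trans and the new hydroxyl cis to the ester, which sets the carbinol centre (future C4a) in the absolute sense needed while the ester centre serves as a relay that is corrected in step 10.

Step 7
Reactants: 12 methyl (1S,5S)-5-hydroxy-5-[(3S)-5-hydroxy-3-methylpent-1-yn-1-yl]-3-methylcyclohex-3-ene-1-carboxylate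
Product: 13 methyl (1S,5R)-5-hydroxy-5-[(1Z,3S)-5-hydroxy-3-methylpent-1-en-1-yl]-3-methylcyclohex-3-ene-1-carboxylate
Conditions: H2 (1 atm), Pd/CaCO3 poisoned with Pb(OAc)2, quinoline, EtOAc, rt
Reagents that add atoms: none
Why: Lindlar-type semihydrogenation adds H2 syn to the alkyne to give the (Z)-alkene needed for ring closure, the trisubstituted ring olefin being inert (the descriptor at the carbinol carbon changes only because the priorities change).

Step 8
Reactants: 13 methyl (1S,5R)-5-hydroxy-5-[(1Z,3S)-5-hydroxy-3-methylpent-1-en-1-yl]-3-methylcyclohex-3-ene-1-carboxylate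
Product: 14 methyl (1S,5R)-5-hydroxy-3-methyl-5-[(1Z,3S)-3-methyl-5-oxopent-1-en-1-yl]cyclohex-3-ene-1-carboxylate
Conditions: TEMPO (10 mol%), PhI(OAc)2 (1.1 equiv), CH2Cl2, 0 °C
Reagents that add atoms: none
Why: Oxoammonium (TEMPO) oxidation is selective for the primary alcohol, the tertiary allylic alcohol cannot be oxidised, and no stereocentre is touched.

Step 9
Reactants: 14 methyl (1S,5R)-5-hydroxy-3-methyl-5-[(1Z,3S)-3-methyl-5-oxopent-1-en-1-yl]cyclohex-3-ene-1-carboxylate
Product: 15 methyl (1S,2R,4aR,6S,8S,8aR)-1-formyl-4a-hydroxy-2,8-dimethyl-1,2,4a,5,6,7,8,8a-octahydronaphthalene-6-carboxylate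
Conditions: [Ir(Fmppy)2(dtbbpy)]PF6 (1 mol%; Fmppy = 2-(4-fluorophenyl)-4-methylpyridine, dtbbpy = 4,4′-di-tert-butyl-2,2′-bipyridine), (2R,5R)-5-benzyl-2-tert-butyl-3-methylimidazolidin-4-one trifluoroacetate (20 mol%), 2,4,6-triisopropylbenzenethiol (10 mol%), DME, 450 nm LEDs, −40 °C
Reagents that add atoms: none
Why: Photoredox/enamine/hydrogen-atom-transfer triple catalysis (α-alkylation of an aldehyde with an unactivated olefin, intramolecular): the excited iridium complex oxidises the enamine to an electrophilic α-formyl (enaminyl) radical that adds 6-exo to the less substituted olefinic carbon C8a, the (Z)-tether on C4a allowing only suprafacial delivery so that the new C1–C8a bond is cis to the C4a–C4 bond (cis-decalin, H8a syn to OH), the tertiary C8 radical then takes hydrogen from the thiol on the face away from the new axial C8a–C1 bond (methyl equatorial and cis to C1), and C1 forms trans to the C2 methyl in the chair-like transition state and remains epimerisable.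

Step 10
Reactants: 15 methyl (1S,2R,4aR,6S,8S,8aR)-1-formyl-4a-hydroxy-2,8-dimethyl-1,2,4a,5,6,7,8,8a-octahydronaphthalene-6-carboxylate
Product: 17 (1S,2R,4aR,6R,8S,8aR)-1-formyl-4a-hydroxy-2,8-dimethyl-1,2,4a,5,6,7,8,8a-octahydronaphthalene-6-carboxylic acid, via C6-epimerised methyl ester 16 (not isolated)
Conditions: NaOMe (0.3 equiv), MeOH, 50 °C, Ar; then H2O, LiOH (3 equiv), rt; then 1 M HCl to pH 3 at 0 °C
Reagents that add atoms: lithium hydroxide, [Li+].[OH-]
Why: Base-mediated thermodynamic epimerisation followed by saponification: C6 (α to the ester) and C1 (α to the aldehyde) equilibrate through their enolates to the cis-decalin chair in which formyl, ester and both methyl groups are equatorial, relieving the 1,3-diaxial hydroxyl/ester arrangement of 15 (a lactone through the tertiary alcohol is disfavoured in methanol and reopens), after which hydroxide cleaves the unhindered equatorial methyl ester.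

Step 11
Reactants: 18 1H-pyrrole-2,5-dione (maleimide)
Product: 19 3-(phenylsulfonyl)pyrrolidine-2,5-dione (racemic)
Conditions: PhSO2Na (1.1 equiv), AcOH (1.2 equiv), EtOH/H2O, rt
Reagents that add atoms: sodium benzenesulfinate, [Na+].[O-]S(=O)c1ccccc1
Why: Conjugate (sulfa-Michael) addition of the sulfinate sulfur to the maleimide; the new centre is racemic and is destroyed in step 13.

Step 12
Reactants: 20 hept-1-ene; 21 methyl prop-2-en-1-yl carbonate (allyl methyl carbonate)
Product: 22 methyl (2E)-oct-2-en-1-yl carbonate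
Conditions: second-generation Grubbs catalyst (2 mol%), 20 (4 equiv), CH2Cl2, 40 °C
Reagents that add atoms: none
Why: Olefin cross-metathesis of two terminal alkenes with loss of ethene, the excess of hept-1-ene driving conversion and the thermodynamic preference giving mainly the (E)-allylic carbonate.

Step 13
Reactants: 19 3-(phenylsulfonyl)pyrrolidine-2,5-dione; 22 methyl (2E)-oct-2-en-1-yl carbonate
Product: 24 3-[(3S)-oct-1-en-3-yl]-1H-pyrrole-2,5-dione, via sulfonyl adduct 23 (not isolated)
Conditions: 19, NaH (2.1 equiv), THF, 0 °C; [Ir(cod)Cl]2 (2 mol%), (Ra,R,R)-BINOL N,N-bis(1-phenylethyl)phosphoramidite (4 mol%), 22, rt; then AcOH (2.1 equiv), DBU (3 equiv), 40 °C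
Reagents that add atoms: none
Why: Ir-catalysed branched-selective asymmetric allylic alkylation in which the soft α-sulfonyl carbanion of the dianion of 19 (carbon reacting in preference to the imide nitrogen) attacks the substituted terminus of the allyl–iridium intermediate under phosphoramidite control, which sets the (S) side-chain stereocentre, and DBU then expels benzenesulfinate by E1cB through the ring CH2 of 23 to unveil the maleimide.

Step 14
Reactants: 17 (1S,2R,4aR,6R,8S,8aR)-1-formyl-4a-hydroxy-2,8-dimethyl-1,2,4a,5,6,7,8,8a-octahydronaphthalene-6-carboxylic acid; 24 3-[(3S)-oct-1-en-3-yl]-1H-pyrrole-2,5-dione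
Product: 27 (1S,2R,4aR,6R,8S,8aR)-1-({2,5-dioxo-4-[(3S)-oct-1-en-3-yl]-2,5-dihydro-1H-pyrrol-3-yl}carbonyl)-4a-hydroxy-2,8-dimethyl-1,2,4a,5,6,7,8,8a-octahydronaphthalene-6-carboxylic acid (CNP0326775.3), via acylsuccinimide 25 (not isolated), via bromide 26 (not isolated)
Conditions: 17 (1.3 equiv), 24, (n-Bu4N)4W10O32 (2 mol%), MeCN, 390 nm LEDs, rt, Ar; then N-bromosuccinimide (1.05 equiv), 0 °C; then Et3N (3 equiv), 0 °C, 10 min; cold dilute HCl work-up
Reagents that add atoms: none
Why: Decatungstate-photocatalysed hydroacylation (Giese-type acyl radical addition) in which the excited polyoxometalate abstracts the formyl hydrogen of 17, the nucleophilic acyl radical adds to the unsubstituted carbon of the electron-poor maleimide faster than it loses CO and hydrogen back-transfer gives β-keto imide 25, whose enol is brominated between the two carbonyl groups and dehydrobrominated by Et3N to restore the maleimide, no stereocentre of either partner being a radical or carbanion site and the two new ring centres of 25 being erased.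

**Compound list**

1 | methyl pent-4-enoate | COC(=O)CCC=C | starting material
2 | 3-bromoprop-1-ene (allyl bromide) | C=CCBr | starting material
3 | methyl 2-(prop-2-en-1-yl)pent-4-enoate | COC(=O)C(CC=C)CC=C | intermediate
4 | methyl 4-oxo-2-(2-oxopropyl)pentanoate | COC(=O)C(CC(C)=O)CC(C)=O | intermediate
5 | methyl (1S)-3-hydroxy-3-methyl-5-oxocyclohexane-1-carboxylate (ketol, either carbinol epimer) | O=C1C[C@@H](C(=O)OC)CC(C)(O)C1 | intermediate
6 | methyl (1S)-3-methyl-5-oxocyclohex-3-ene-1-carboxylate | O=C1C[C@@H](C(=O)OC)CC(C)=C1 | intermediate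
7 | (E)-but-2-enal | C/C=C/C=O | starting material
8 | ethynyltri(propan-2-yl)silane (acetylene carrying a triisopropylsilyl protecting group) | C#C[Si](C(C)C)(C(C)C)C(C)C | starting material
9 | (3S)-3-methyl-5-[tri(propan-2-yl)silyl]pent-4-ynal | O=CC[C@H](C)C#C[Si](C(C)C)(C(C)C)C(C)C | intermediate
10 | (3S)-3-methyl-5-[tri(propan-2-yl)silyl]pent-4-yn-1-ol | OCC[C@H](C)C#C[Si](C(C)C)(C(C)C)C(C)C | intermediate
11 | (3S)-3-methylpent-4-yn-1-ol | OCC[C@H](C)C#C | intermediate
12 | methyl (1S,5S)-5-hydroxy-5-[(3S)-5-hydroxy-3-methylpent-1-yn-1-yl]-3-methylcyclohex-3-ene-1-carboxylate | OCC[C@H](C)C#C[C@]1(O)C[C@@H](C(=O)OC)CC(C)=C1 | intermediate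
13 | methyl (1S,5R)-5-hydroxy-5-[(1Z,3S)-5-hydroxy-3-methylpent-1-en-1-yl]-3-methylcyclohex-3-ene-1-carboxylate | OCC[C@H](C)/C=C\[C@]1(O)C[C@@H](C(=O)OC)CC(C)=C1 | intermediate
14 | methyl (1S,5R)-5-hydroxy-3-methyl-5-[(1Z,3S)-3-methyl-5-oxopent-1-en-1-yl]cyclohex-3-ene-1-carboxylate | O=CC[C@H](C)/C=C\[C@]1(O)C[C@@H](C(=O)OC)CC(C)=C1 | intermediate
15 | methyl (1S,2R,4aR,6S,8S,8aR)-1-formyl-4a-hydroxy-2,8-dimethyl-1,2,4a,5,6,7,8,8a-octahydronaphthalene-6-carboxylate | O=C[C@@H]1[C@H]2[C@@H](C)C[C@H](C(=O)OC)C[C@@]2(O)C=C[C@H]1C | intermediate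
16 | methyl (1S,2R,4aR,6R,8S,8aR)-1-formyl-4a-hydroxy-2,8-dimethyl-1,2,4a,5,6,7,8,8a-octahydronaphthalene-6-carboxylate | O=C[C@@H]1[C@H]2[C@@H](C)C[C@@H](C(=O)OC)C[C@@]2(O)C=C[C@H]1C | intermediate
17 | (1S,2R,4aR,6R,8S,8aR)-1-formyl-4a-hydroxy-2,8-dimethyl-1,2,4a,5,6,7,8,8a-octahydronaphthalene-6-carboxylic acid | O=C[C@@H]1[C@H]2[C@@H](C)C[C@@H](C(=O)O)C[C@@]2(O)C=C[C@H]1C | intermediate
18 | 1H-pyrrole-2,5-dione (maleimide) | O=C1C=CC(=O)N1 | starting material
19 | 3-(phenylsulfonyl)pyrrolidine-2,5-dione (racemic) | O=C1CC(S(=O)(=O)c2ccccc2)C(=O)N1 | intermediate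
20 | hept-1-ene | C=CCCCCC | starting material
21 | methyl prop-2-en-1-yl carbonate | C=CCOC(=O)OC | starting material
22 | methyl (2E)-oct-2-en-1-yl carbonate | CCCCC/C=C/COC(=O)OC | intermediate
23 | 3-[(3S)-oct-1-en-3-yl]-3-(phenylsulfonyl)pyrrolidine-2,5-dione (either C3 epimer) | C=C[C@H](CCCCC)C1(S(=O)(=O)c2ccccc2)CC(=O)NC1=O | intermediate
24 | 3-[(3S)-oct-1-en-3-yl]-1H-pyrrole-2,5-dione | C=C[C@H](CCCCC)C1=CC(=O)NC1=O | intermediate
25 | (1S,2R,4aR,6R,8S,8aR)-1-({2,5-dioxo-4-[(3S)-oct-1-en-3-yl]pyrrolidin-3-yl}carbonyl)-4a-hydroxy-2,8-dimethyl-1,2,4a,5,6,7,8,8a-octahydronaphthalene-6-carboxylic acid (epimers at the two pyrrolidine carbons) | C=C[C@H](CCCCC)C1C(C(=O)[C@@H]2[C@H]3[C@@H](C)C[C@@H](C(=O)O)C[C@@]3(O)C=C[C@H]2C)C(=O)NC1=O | intermediate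
26 | (1S,2R,4aR,6R,8S,8aR)-1-({3-bromo-2,5-dioxo-4-[(3S)-oct-1-en-3-yl]pyrrolidin-3-yl}carbonyl)-4a-hydroxy-2,8-dimethyl-1,2,4a,5,6,7,8,8a-octahydronaphthalene-6-carboxylic acid (epimers at the two pyrrolidine carbons) | C=C[C@H](CCCCC)C1C(Br)(C(=O)[C@@H]2[C@H]3[C@@H](C)C[C@@H](C(=O)O)C[C@@]3(O)C=C[C@H]2C)C(=O)NC1=O | intermediate
27 | (1S,2R,4aR,6R,8S,8aR)-1-({2,5-dioxo-4-[(3S)-oct-1-en-3-yl]-2,5-dihydro-1H-pyrrol-3-yl}carbonyl)-4a-hydroxy-2,8-dimethyl-1,2,4a,5,6,7,8,8a-octahydronaphthalene-6-carboxylic acid | C=C[C@H](CCCCC)C1=C(C(=O)[C@@H]2[C@H]3[C@@H](C)C[C@@H](C(=O)O)C[C@@]3(O)C=C[C@H]2C)C(=O)NC1=O | target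

**Step count and weak points**

Total: 14 steps. Longest linear sequence: 9 steps (1, 2, 3, 6, 7, 8, 9, 10, 14).

The three steps most likely to fail:

Step 9 (the radical ring closure). The enamine radical has not been used on an olefin that sits in a ring next to a fully substituted carbinol; thiyl-mediated Z/E scrambling or premature reduction could compete. The fallback sets out from 14 and comes back at 15 and makes the same radical by a stoichiometric chain process instead of photoredox oxidation. Aldehyde 14 is α-selenenylated with N-(phenylselanyl)phthalimide and catalytic L-prolinamide in CH2Cl2 at 0 °C to give methyl (1S,5R)-5-hydroxy-3-methyl-5-[(1Z,3R)-3-methyl-5-oxo-4-(phenylselanyl)pent-1-en-1-yl]cyclohex-3-ene-1-carboxylate F1 (both epimers at the selenium-bearing carbon). Slow addition of Bu3SnH with Et3B and air in benzene at rt abstracts selenium, the α-formyl radical closes 6-exo onto C8a, and the stannane reduces the C8 radical to give 15.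

Step 13 (allylic alkylation with a hindered, doubly deprotonated nucleophile). Low rate, N-allylation or loss of branched selectivity are the risks. The fallback sets out from 22 and comes back at 24 and builds the imide ring after the alkylation instead of alkylating a preformed ring. The same iridium catalyst couples 22 with the sodium salt of methyl (phenylsulfonyl)acetate, a conventional secondary nucleophile, to give methyl (3S)-3-ethenyl-2-(phenylsulfonyl)octanoate F2 (both C2 epimers). Alkylation with 2-bromoacetamide (K2CO3, DMF, rt) gives methyl (3S)-2-(2-amino-2-oxoethyl)-3-ethenyl-2-(phenylsulfonyl)octanoate F3. Cs2CO3 in MeCN at 50 °C then closes the imide onto the ester and expels sulfinate to give 24.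

Step 14 (fragment union). The photocatalyst may abstract the allylic hydrogen of 24 or the hindered acyl radical may lose CO. The fallback sets out from 17 and 24 and comes back at 25, replacing the acyl radical by an acyl anion equivalent. An intermolecular Stetter reaction (3-benzyl-5-(2-hydroxyethyl)-4-methylthiazolium chloride 20 mol%, Et3N 2.5 equiv, EtOH, 60 °C) adds the Breslow intermediate of 17 to the unsubstituted carbon of 24 and gives 25 directly. Bromination and dehydrobromination then follow as written to reach 27.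

**Further compounds**

F1 | step 9 | methyl (1S,5R)-5-hydroxy-3-methyl-5-[(1Z,3R)-3-methyl-5-oxo-4-(phenylselanyl)pent-1-en-1-yl]cyclohex-3-ene-1-carboxylate | O=CC([Se]c2ccccc2)[C@H](C)/C=C\[C@]1(O)C[C@@H](C(=O)OC)CC(C)=C1
F2 | step 13 | methyl (3S)-3-ethenyl-2-(phenylsulfonyl)octanoate | C=C[C@H](CCCCC)C(C(=O)OC)S(=O)(=O)c1ccccc1
F3 | step 13 | methyl (3S)-2-(2-amino-2-oxoethyl)-3-ethenyl-2-(phenylsulfonyl)octanoate | C=C[C@H](CCCCC)C(CC(N)=O)(C(=O)OC)S(=O)(=O)c1ccccc1
F0 | step 14 | none | none
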